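**Retrosynthetic overview**
- The target is unmasked last by one global BBr3 cleavage of four aryl methyl ethers and one methyl ester.
- The pyranone ring (ring C) is the only ring built: acid cyclodehydration of a 1-(2-hydroxyaryl)butane-1,3-dione.
- That diketone comes from Claisen C-acylation of an o-hydroxyacetophenone dianion (ring A piece) with a homophthalate half-ester chloride (ring B piece).
- Ring A piece: 5-heptylresorcinol, Nencki acetylation, selective para-O-methylation.
- Ring B piece: 2,4,5-trimethoxybenzoic acid, directed ortho-lithiation/methylation, esterification, lateral lithiation/carboxylation. Both benzene rings are bought.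

Assumption: the SMILES contains no stereocentre or stereogenic double bond, so the target is achiral and no stereocontrol is needed.

**Step 1**
Reactants: 1 5-heptylbenzene-1,3-diol (5-heptylresorcinol)
Product: 2 1-(2-heptyl-4,6-dihydroxyphenyl)ethan-1-one
Conditions: AcOH, ZnCl2, 140 °C
Reagents that add atoms: acetic acid CC(=O)O
Why: Nencki (Friedel–Crafts) C-acylation goes para to one OH and ortho to the other rather than to the crowded carbon between the two hydroxyls, giving the chelated ketone; no stereocentre is formed.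

**Step 2**
Reactants: 2 1-(2-heptyl-4,6-dihydroxyphenyl)ethan-1-one
Product: 3 1-(2-heptyl-6-hydroxy-4-methoxyphenyl)ethan-1-one
Conditions: MeI (1.1 equiv), K2CO3 (1.2 equiv), acetone, reflux
Reagents that add atoms: iodomethane CI
Why: Williamson etherification is selective for the para hydroxyl because the ortho hydroxyl is hydrogen-bonded to the ketone and much less nucleophilic.

**Step 3**
Reactants: 4 2,4,5-trimethoxybenzoic acid
Product: 6 3,4,6-trimethoxy-2-methylbenzoic acid, via dilithiated benzoate 5 (not isolated)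
Conditions: s-BuLi (2.2 equiv), TMEDA (2.2 equiv), THF, −78 °C; then inverse addition to excess MeI, −78 °C → rt; aq. HCl
Reagents that add atoms: iodomethane CI
Why: Directed ortho-metalation: the lithium carboxylate, reinforced by the neighbouring methoxy group, directs s-BuLi/TMEDA to the only C–H ortho to the acid, and the aryllithium is methylated by SN2 on MeI.

**Step 4**
Reactants: 6 3,4,6-trimethoxy-2-methylbenzoic acid
Product: 7 methyl 3,4,6-trimethoxy-2-methylbenzoate
Conditions: MeI (1.5 equiv), K2CO3 (1.5 equiv), DMF, rt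
Reagents that add atoms: iodomethane CI
Why: Carboxylate O-alkylation (SN2 at the methyl of MeI) is not slowed by the two ortho substituents that would block a Fischer esterification.

**Step 5**
Reactants: 7 methyl 3,4,6-trimethoxy-2-methylbenzoate
Product: 9 2-[2-(methoxycarbonyl)-3,5,6-trimethoxyphenyl]acetic acid, via benzylic lithium 8 (not isolated)
Conditions: LiN(i-Pr)2 (LDA, commercial solution, 1.2 equiv), THF, −78 °C; then transfer onto excess solid CO2, −78 °C → rt; aq. HCl
Reagents that add atoms: carbon dioxide O=C=O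
Why: Lateral (benzylic) lithiation of the o-toluate gives an ester-stabilised benzylic anion that is carboxylated, while the di-ortho-substituted ester resists self-condensation.

**Step 6**
Reactants: 3 1-(2-heptyl-6-hydroxy-4-methoxyphenyl)ethan-1-one; 9 2-[2-(methoxycarbonyl)-3,5,6-trimethoxyphenyl]acetic acid
Product: 13 methyl 2-[(5-heptyl-7-methoxy-4-oxo-4H-chromen-2-yl)methyl]-3,4,6-trimethoxybenzoate, via acid chloride 10 (not isolated), via dilithium enolate 11 (not isolated), via 1,3-diketone 12 (not isolated)
Conditions: 9, (COCl)2, cat. DMF, CH2Cl2, 0 °C → rt, evaporate; 3, LiN(SiMe3)2 (3.1 equiv), THF, −78 → −10 °C; add 10, −78 → 0 °C; aq. HCl; crude 12, cat. conc. HCl, MeOH, 60 °C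
Reagents that add atoms: none
Why: Crossed Claisen C-acylation of the phenoxide–enolate dianion by the acid chloride (or the aryl ketene it forms with base) gives the β-diketone, any O-acyl ester converging by Baker–Venkataraman shift, and acid-catalysed cyclodehydration then closes the chromone; no stereocentre is formed.

**Step 7**
Reactants: 13 methyl 2-[(5-heptyl-7-methoxy-4-oxo-4H-chromen-2-yl)methyl]-3,4,6-trimethoxybenzoate
Product: 14 2-[(5-heptyl-7-hydroxy-4-oxo-4H-chromen-2-yl)methyl]-3,4,6-trihydroxybenzoic acid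
Conditions: BBr3 (12 equiv), CH2Cl2, −78 °C → rt, 16 h; degassed ice-water work-up under Ar
Reagents that add atoms: none
Why: Lewis-acid-mediated dealkylation: BBr3 cleaves the four aryl methyl ethers and, by the same bromide attack on the O-methyl of the boron-chelated ester, the hindered methyl ester, so no attack at the shielded acyl carbon is needed.

**Compound list**
1 | 5-heptylbenzene-1,3-diol (5-heptylresorcinol) | CCCCCCCc1cc(O)cc(O)c1 | starting material
2 | 1-(2-heptyl-4,6-dihydroxyphenyl)ethan-1-one | CCCCCCCc1cc(O)cc(O)c1C(C)=O | intermediate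
3 | 1-(2-heptyl-6-hydroxy-4-methoxyphenyl)ethan-1-one | CCCCCCCc1cc(OC)cc(O)c1C(C)=O | intermediate
4 | 2,4,5-trimethoxybenzoic acid | COc1cc(OC)c(OC)cc1C(=O)O | starting material
5 | lithium 2-lithio-3,4,6-trimethoxybenzoate (dilithiated benzoate) | [Li]c1c(OC)c(OC)cc(OC)c1C(=O)O[Li] | intermediate
6 | 3,4,6-trimethoxy-2-methylbenzoic acid | Cc1c(OC)c(OC)cc(OC)c1C(=O)O | intermediate
7 | methyl 3,4,6-trimethoxy-2-methylbenzoate | Cc1c(OC)c(OC)cc(OC)c1C(=O)OC | intermediate
8 | methyl 2-(lithiomethyl)-3,4,6-trimethoxybenzoate (benzylic lithium) | [Li]Cc1c(OC)c(OC)cc(OC)c1C(=O)OC | intermediate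
9 | 2-[2-(methoxycarbonyl)-3,5,6-trimethoxyphenyl]acetic acid | OC(=O)Cc1c(OC)c(OC)cc(OC)c1C(=O)OC | intermediate
10 | methyl 2-(2-chloro-2-oxoethyl)-3,4,6-trimethoxybenzoate (acid chloride) | ClC(=O)Cc1c(OC)c(OC)cc(OC)c1C(=O)OC | intermediate
11 | dilithium salt of 3 (lithium phenoxide, lithium enolate of the acetyl group) | [Li]OC(=C)c1c(CCCCCCC)cc(OC)cc1O[Li] | intermediate
12 | methyl 2-[4-(2-heptyl-6-hydroxy-4-methoxyphenyl)-2,4-dioxobutyl]-3,4,6-trimethoxybenzoate (1,3-diketone) | CCCCCCCc1cc(OC)cc(O)c1C(=O)CC(=O)Cc1c(OC)c(OC)cc(OC)c1C(=O)OC | intermediate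
13 | methyl 2-[(5-heptyl-7-methoxy-4-oxo-4H-chromen-2-yl)methyl]-3,4,6-trimethoxybenzoate | CCCCCCCc1cc(OC)cc2oc(Cc3c(OC)c(OC)cc(OC)c3C(=O)OC)cc(=O)c12 | intermediate
14 | 2-[(5-heptyl-7-hydroxy-4-oxo-4H-chromen-2-yl)methyl]-3,4,6-trihydroxybenzoic acid | CCCCCCCc1cc(O)cc2oc(Cc3c(O)c(O)cc(O)c3C(=O)O)cc(=O)c12 | target

**Totals**
Total step count: 7.
Longest linear sequence: 5 steps (steps 3, 4, 5, 6 and 7, from 2,4,5-trimethoxybenzoic acid 4).

**Steps most likely to fail, with fallbacks**

Step 3 (ortho-lithiation/methylation). Possible failures are lithiation between the two methoxy groups, displacement of the ortho methoxy group by s-BuLi, or over-methylation to the ethyl compound. The fallback sets out from 4 and comes back at 6 without any organolithium. Carboxylate-directed C–H activation with catalytic Pd(OAc)2 and K2HPO4 in CH2Br2 at 140 °C can only palladate the single C–H ortho to the acid. Alkylation and lactonisation give the phthalide 4,5,7-trimethoxy-2-benzofuran-1(3H)-one F1. Hydrogenolysis of its benzylic C–O bond (H2, Pd/C, AcOH, cat. HClO4, 60 °C) opens the lactone to 6.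

Step 6 (Claisen acylation/cyclodehydration). The CH2 of the acyl donor is acidic, so proton transfer or ketene side reactions can compete, and the diketone enolate can close onto the aromatic ester in a Dieckmann reaction to give a naphthalenediol. The fallback sets out from 3 and comes back at 13, using acid chloride 10 made from 9 as before, and avoids both strong base and a free diketone. α-Bromination of 3 with CuBr2 in EtOAc/CHCl3 at reflux gives 2-bromo-1-(2-heptyl-6-hydroxy-4-methoxyphenyl)ethan-1-one F2. PPh3 in toluene converts it into [2-(2-heptyl-6-hydroxy-4-methoxyphenyl)-2-oxoethyl]triphenylphosphonium bromide F3. Aqueous Na2CO3 gives the stabilised ylide 1-(2-heptyl-6-hydroxy-4-methoxyphenyl)-2-(triphenylphosphoranylidene)ethan-1-one F4. Heating F4 with 10 and pyridine in toluene acylates the phenol to 3-heptyl-5-methoxy-2-[(triphenylphosphoranylidene)acetyl]phenyl [2-(methoxycarbonyl)-3,5,6-trimethoxyphenyl]acetate F5. Its ylide carbon attacks the new aryl ester carbonyl in an intramolecular Wittig olefination that closes the pyranone ring and gives 13 directly.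

Step 7 (global deprotection). The hindered, chelated methyl ester may survive BBr3 at room temperature, and forcing conditions endanger the air-sensitive, decarboxylation-prone trihydroxybenzoic acid. The fallback sets out from 13 and comes back at 14 in two stages. LiI in pyridine at reflux removes the ester methyl by SN2 attack of iodide and gives, after acidification, 2-[(5-heptyl-7-methoxy-4-oxo-4H-chromen-2-yl)methyl]-3,4,6-trimethoxybenzoic acid F6. BBr3 in CH2Cl2 (−78 → 0 °C) then only has to cleave the four aryl methyl ethers to reach 14.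

**Further compounds**
F1 | step 3 | 4,5,7-trimethoxy-2-benzofuran-1(3H)-one | O=C1OCc2c(OC)c(OC)cc(OC)c12
F2 | step 6 | 2-bromo-1-(2-heptyl-6-hydroxy-4-methoxyphenyl)ethan-1-one | CCCCCCCc1cc(OC)cc(O)c1C(=O)CBr
F3 | step 6 | [2-(2-heptyl-6-hydroxy-4-methoxyphenyl)-2-oxoethyl]triphenylphosphonium bromide | CCCCCCCc1cc(OC)cc(O)c1C(=O)C[P+](c1ccccc1)(c1ccccc1)c1ccccc1.[Br-]
F4 | step 6 | 1-(2-heptyl-6-hydroxy-4-methoxyphenyl)-2-(triphenylphosphoranylidene)ethan-1-one | CCCCCCCc1cc(OC)cc(O)c1C(=O)C=P(c1ccccc1)(c1ccccc1)c1ccccc1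
F5 | step 6 | 3-heptyl-5-methoxy-2-[(triphenylphosphoranylidene)acetyl]phenyl [2-(methoxycarbonyl)-3,5,6-trimethoxyphenyl]acetate | CCCCCCCc1cc(OC)cc(OC(=O)Cc2c(OC)c(OC)cc(OC)c2C(=O)OC)c1C(=O)C=P(c1ccccc1)(c1ccccc1)c1ccccc1
F6 | step 7 | 2-[(5-heptyl-7-methoxy-4-oxo-4H-chromen-2-yl)methyl]-3,4,6-trimethoxybenzoic acid | CCCCCCCc1cc(OC)cc2oc(Cc3c(OC)c(OC)cc(OC)c3C(=O)O)cc(=O)c12
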